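**Retrosynthetic overview**
1. Target ⇐ desilylation of its bis-TIPS ether ⇐ all-cis oxolane from one enantioselective hydrogenation of a 2-aryl-3-(hydroxymethyl)-4-benzylfuran (both furan C=C saturated from one face, fixing C2, C3 and C4 together).
2. Furan ⇐ Feist–Benary annulation of an aryl β-ketoester with the ring-A α-chloroketone (from homovanillic acid), then reduction of all three esters.
3. β-Ketoester ⇐ aryl aldehyde + ethyl diazoacetate; each trans-dihydrobenzofuran ⇐ Rh(II)-catalysed asymmetric intramolecular C–H insertion of an aryl diazoacetate (5-iodovanillin, Mitsunobu ether, Pd coupling with ethyl diazoacetate), then C3 epimerisation; the two units use enantiomeric catalysts.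
4. Ring order: dihydrobenzofuran carrying the terminal guaiacyl ring → second dihydrobenzofuran → furan → oxolane (last ring, last three stereocentres).
5. Carbon sources: vanillin, 5-iodovanillin (twice), ethyl diazoacetate (three times), homovanillic acid.

Assumption: Rh2(S-PTTL)4 gives the (2R)-dihydrobenzofuran and Ru/(R,R)-SINpEt the (2R,3R,4R)-oxolane; if a sense of induction is the reverse, the antipodal catalyst is used in that step; 5-iodovanillin, ethyl diazoacetate, homovanillic acid and both catalyst antipodes are bought.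

Abbreviations: TIPS = triisopropylsilyl; ArT = 3-methoxy-4-(triisopropylsilyloxy)phenyl; DB2E = (2S,3S)-3-(ethoxycarbonyl)-7-methoxy-2-ArT-2,3-dihydro-1-benzofuran-5-yl; DB2H = (2S,3R)-3-(hydroxymethyl)-7-methoxy-2-ArT-2,3-dihydro-1-benzofuran-5-yl; PTTL = N-phthaloyl-tert-leucinate.

**Route**

Step 1
Reactants: 1 vanillin
Product: 3 [3-methoxy-4-(triisopropylsilyloxy)phenyl]methanol, via TIPS-vanillin 2 (not isolated)
Conditions: TIPSCl, imidazole, CH2Cl2, rt; then MeOH, NaBH4, 0 °C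
Reagents that add atoms: triisopropylsilyl chloride CC(C)[Si](Cl)(C(C)C)C(C)C
Why: Phenol silylation followed in the same flask by borohydride reduction of the aldehyde; no stereocentre is formed.

Step 2
Reactants: 3 [3-methoxy-4-(triisopropylsilyloxy)phenyl]methanol; 4 5-iodovanillin
Product: 5 3-iodo-5-methoxy-4-[(ArT)methoxy]benzaldehyde
Conditions: PPh3, DIAD, THF, 0 °C → rt
Reagents that add atoms: none
Why: Mitsunobu etherification, in which the acidic iodophenol is alkylated by the primary benzylic alcohol under neutral conditions that spare the aldehyde and silyl ether.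

Step 3
Reactants: 5 3-iodo-5-methoxy-4-[(ArT)methoxy]benzaldehyde; 6 ethyl diazoacetate
Product: 7 ethyl 2-diazo-2-{5-formyl-3-methoxy-2-[(ArT)methoxy]phenyl}acetate
Conditions: Pd(PPh3)4 (10 mol%), Ag2CO3 (0.5 equiv), Et3N, toluene, rt
Reagents that add atoms: none
Why: Pd-catalysed cross-coupling of an aryl iodide with the C–H bond of ethyl diazoacetate keeps the diazo group and gives the aryl diazoacetate in one step.

Step 4
Reactants: 7 ethyl 2-diazo-2-{5-formyl-3-methoxy-2-[(ArT)methoxy]phenyl}acetate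
Product: 9 ethyl (2S,3S)-5-formyl-7-methoxy-2-ArT-2,3-dihydro-1-benzofuran-3-carboxylate (2,3-trans), via cis-(2S,3R) ester 8 (not isolated)
Conditions: Rh2(R-PTTL)4 (2 mol%), toluene, −60 °C; then DBU (0.5 equiv), 0 °C → rt
Reagents that add atoms: none
Why: Rh(II)-carbenoid intramolecular 1,5 C–H insertion into the benzylic ether CH2 closes the ring cis with C2 set (S) by the chiral carboxylate catalyst, and DBU then epimerises C3 (α to the ester) to the more stable 2,3-trans isomer without touching C2.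

Step 5
Reactants: 9 ethyl (2S,3S)-5-formyl-7-methoxy-2-ArT-2,3-dihydro-1-benzofuran-3-carboxylate
Product: 10 ethyl (2S,3S)-5-(hydroxymethyl)-7-methoxy-2-ArT-2,3-dihydro-1-benzofuran-3-carboxylate
Conditions: NaBH4, EtOH–THF, 0 °C
Reagents that add atoms: none
Why: Chemoselective borohydride reduction of the aryl aldehyde; the ester, silyl ether and both stereocentres are untouched at 0 °C.

Step 6
Reactants: 10 ethyl (2S,3S)-5-(hydroxymethyl)-7-methoxy-2-ArT-2,3-dihydro-1-benzofuran-3-carboxylate; 4 5-iodovanillin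
Product: 11 3-iodo-5-methoxy-4-[(DB2E)methoxy]benzaldehyde
Conditions: PPh3, DIAD, THF, 0 °C → rt
Reagents that add atoms: none
Why: Second Mitsunobu etherification of 5-iodovanillin, now with the electron-rich primary benzylic alcohol of the first dihydrobenzofuran; no stereocentre is involved.

Step 7
Reactants: 11 3-iodo-5-methoxy-4-[(DB2E)methoxy]benzaldehyde; 6 ethyl diazoacetate
Product: 12 ethyl 2-diazo-2-{5-formyl-3-methoxy-2-[(DB2E)methoxy]phenyl}acetate
Conditions: Pd(PPh3)4 (10 mol%), Ag2CO3 (0.5 equiv), Et3N, toluene, rt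
Reagents that add atoms: none
Why: Same Pd-catalysed aryl iodide / diazoacetate C–H cross-coupling as in step 3, under mild base that leaves the trans ester of the first ring unchanged.

Step 8
Reactants: 12 ethyl 2-diazo-2-{5-formyl-3-methoxy-2-[(DB2E)methoxy]phenyl}acetate
Product: 14 ethyl (2R,3R)-2-(DB2E)-5-formyl-7-methoxy-2,3-dihydro-1-benzofuran-3-carboxylate (new ring 2,3-trans), via cis-(2R,3S) ester 13 (not isolated)
Conditions: Rh2(S-PTTL)4 (2 mol%), toluene, −60 °C; then DBU (0.5 equiv), 0 °C → rt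
Reagents that add atoms: none
Why: Catalyst-controlled Rh(II)-carbenoid 1,5 C–H insertion with the antipodal catalyst sets the new C2 as R independently of the remote first ring, and DBU epimerises the new C3 to trans (the first ring is already at its trans equilibrium).

Step 9
Reactants: 14 ethyl (2R,3R)-2-(DB2E)-5-formyl-7-methoxy-2,3-dihydro-1-benzofuran-3-carboxylate; 6 ethyl diazoacetate
Product: 15 ethyl (2R,3R)-2-(DB2E)-5-(3-ethoxy-3-oxopropanoyl)-7-methoxy-2,3-dihydro-1-benzofuran-3-carboxylate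
Conditions: NbCl5 (5 mol%), CH2Cl2, 0 °C → rt
Reagents that add atoms: none
Why: Roskamp homologation, in which Lewis-acid-promoted addition of the diazoacetate to the aldehyde and 1,2-hydride shift with loss of N2 give the aryl β-ketoester without base.

Step 10
Reactants: 16 homovanillic acid
Product: 18 2-[3-methoxy-4-(triisopropylsilyloxy)phenyl]acetic acid, via bis-silyl ester 17 (not isolated)
Conditions: TIPSCl (2.2 equiv), imidazole, DMF, rt; then THF–H2O–AcOH, rt
Reagents that add atoms: triisopropylsilyl chloride CC(C)[Si](Cl)(C(C)C)C(C)C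
Why: Exhaustive silylation followed by selective hydrolysis of the labile silyl ester leaves only the robust aryl TIPS ether.

Step 11
Reactants: 18 2-[3-methoxy-4-(triisopropylsilyloxy)phenyl]acetic acid
Product: 21 1-chloro-3-ArT-propan-2-one, via acid chloride 19 (not isolated), via diazoketone 20 (not isolated)
Conditions: (COCl)2, DMF (cat.), CH2Cl2, 0 °C → rt; then CH2N2 (2.5 equiv), Et2O, 0 °C; then HCl (2 M in Et2O), 0 °C
Reagents that add atoms: oxalyl chloride ClC(=O)C(=O)Cl (Cl of 19 only); diazomethane C=[N+]=[N-]; hydrogen chloride Cl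
Why: Acylation of diazomethane by the arylacetyl chloride and hydrochlorination of the diazoketone (Nierenstein-type sequence) is the standard way to a benzyl chloromethyl ketone.

Step 12
Reactants: 15 ethyl (2R,3R)-2-(DB2E)-5-(3-ethoxy-3-oxopropanoyl)-7-methoxy-2,3-dihydro-1-benzofuran-3-carboxylate; 21 1-chloro-3-ArT-propan-2-one
Product: 23 ethyl 2-[(2R,3R)-2-(DB2E)-3-(ethoxycarbonyl)-7-methoxy-2,3-dihydro-1-benzofuran-5-yl]-4-(ArT-methyl)furan-3-carboxylate, via hydroxydihydrofuran 22 (not isolated)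
Conditions: pyridine, 60 °C; then TsOH·H2O (10 mol%), toluene, 40 °C
Reagents that add atoms: none
Why: Feist–Benary furan synthesis, in which under weak amine base the ketoester α-carbon adds to the ketone carbonyl of the chloroketone, the enol oxygen displaces chloride and acid dehydrates the 4-hydroxy-dihydrofuran, placing aryl at C2, ester at C3, benzyl at C4 and H at C5.

Step 13
Reactants: 23 ethyl 2-[(2R,3R)-2-(DB2E)-3-(ethoxycarbonyl)-7-methoxy-2,3-dihydro-1-benzofuran-5-yl]-4-(ArT-methyl)furan-3-carboxylate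
Product: 24 {2-[(2R,3S)-2-(DB2H)-3-(hydroxymethyl)-7-methoxy-2,3-dihydro-1-benzofuran-5-yl]-4-(ArT-methyl)furan-3-yl}methanol
Conditions: DIBAL-H (10 equiv), CH2Cl2, −78 → 0 °C; Rochelle salt work-up
Reagents that add atoms: none
Why: Global hydride reduction of the three ethyl esters to primary alcohols, which leaves the trans ring stereocentres in place (descriptors at C3 change only because of CIP priorities) and spares the aryl TIPS ethers.

Step 14
Reactants: 24 {2-[(2R,3S)-2-(DB2H)-3-(hydroxymethyl)-7-methoxy-2,3-dihydro-1-benzofuran-5-yl]-4-(ArT-methyl)furan-3-yl}methanol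
Product: 25 [(2R,3R,4R)-2-[(2R,3S)-2-(DB2H)-3-(hydroxymethyl)-7-methoxy-2,3-dihydro-1-benzofuran-5-yl]-4-(ArT-methyl)oxolan-3-yl]methanol (oxolane all-cis)
Conditions: Ru[(R,R)-SINpEt]2 catalyst (10 mol%; preformed from Ru(cod)(2-methylallyl)2, (R,R)-SINpEt·HBF4 and KOtBu in hexane, 70 °C), H2 (100 bar), toluene/t-AmOH, 25–40 °C
Reagents that add atoms: none
Why: Proposed new method: catalytic asymmetric dearomatising hydrogenation of a 2,3,4-trisubstituted furan, in which the chiral Ru–bis(NHC) hydride binds one furan face and transfers both H2 to that face without releasing a partly reduced species (the less hindered C4=C5 first, the second H2 also anti to the new C4 benzyl group), so the three new H are syn and aryl, CH2OH and benzyl end all-cis as (2R,3R,4R); closest known reaction is the Ru–SINpEt asymmetric hydrogenation of 2,5- and 2,4-disubstituted aryl furans and benzofurans to cis products, and the neutral medium avoids acid epimerisation of the benzylic C2.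

Step 15
Reactants: 25 [(2R,3R,4R)-2-[(2R,3S)-2-(DB2H)-3-(hydroxymethyl)-7-methoxy-2,3-dihydro-1-benzofuran-5-yl]-4-(ArT-methyl)oxolan-3-yl]methanol
Product: 26 {(2R,3S)-2-[(2S,3R)-2-(4-hydroxy-3-methoxyphenyl)-3-(hydroxymethyl)-7-methoxy-2,3-dihydro-1-benzofuran-5-yl]-5-[(2R,3R,4R)-4-(4-hydroxy-3-methoxybenzyl)-3-(hydroxymethyl)oxolan-2-yl]-7-methoxy-2,3-dihydro-1-benzofuran-3-yl}methanol (CNP0395728.1)
Conditions: TBAF (3 equiv), AcOH (3 equiv), THF, 0 °C → rt
Reagents that add atoms: none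
Why: Fluoride cleavage of both aryl silyl ethers under acetic-acid buffering, which is neither acidic enough to epimerise the all-cis benzylic ether nor basic enough to open the p-hydroxyphenyl dihydrobenzofuran.

**Compound list**
1 | vanillin (4-hydroxy-3-methoxybenzaldehyde) | COc1cc(C=O)ccc1O | starting material
2 | 3-methoxy-4-(triisopropylsilyloxy)benzaldehyde | COc1cc(C=O)ccc1O[Si](C(C)C)(C(C)C)C(C)C | intermediate
3 | [3-methoxy-4-(triisopropylsilyloxy)phenyl]methanol | COc1cc(CO)ccc1O[Si](C(C)C)(C(C)C)C(C)C | intermediate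
4 | 5-iodovanillin (4-hydroxy-3-iodo-5-methoxybenzaldehyde) | COc1cc(C=O)cc(I)c1O | starting material
5 | 3-iodo-5-methoxy-4-{[3-methoxy-4-(triisopropylsilyloxy)phenyl]methoxy}benzaldehyde | COc1cc(C=O)cc(I)c1OCc1ccc(O[Si](C(C)C)(C(C)C)C(C)C)c(OC)c1 | intermediate
6 | ethyl diazoacetate | CCOC(=O)C=[N+]=[N-] | starting material
7 | ethyl 2-diazo-2-(5-formyl-3-methoxy-2-{[3-methoxy-4-(triisopropylsilyloxy)phenyl]methoxy}phenyl)acetate | CCOC(=O)C(=[N+]=[N-])c1cc(C=O)cc(OC)c1OCc1ccc(O[Si](C(C)C)(C(C)C)C(C)C)c(OC)c1 | intermediate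
8 | ethyl (2S,3R)-5-formyl-7-methoxy-2-[3-methoxy-4-(triisopropylsilyloxy)phenyl]-2,3-dihydro-1-benzofuran-3-carboxylate (cis) | O=Cc1cc(OC)c2c(c1)[C@@H](C(=O)OCC)[C@@H](c1ccc(O[Si](C(C)C)(C(C)C)C(C)C)c(OC)c1)O2 | intermediate
9 | ethyl (2S,3S)-5-formyl-7-methoxy-2-[3-methoxy-4-(triisopropylsilyloxy)phenyl]-2,3-dihydro-1-benzofuran-3-carboxylate (trans) | O=Cc1cc(OC)c2c(c1)[C@H](C(=O)OCC)[C@@H](c1ccc(O[Si](C(C)C)(C(C)C)C(C)C)c(OC)c1)O2 | intermediate
10 | ethyl (2S,3S)-5-(hydroxymethyl)-7-methoxy-2-[3-methoxy-4-(triisopropylsilyloxy)phenyl]-2,3-dihydro-1-benzofuran-3-carboxylate | OCc1cc(OC)c2c(c1)[C@H](C(=O)OCC)[C@@H](c1ccc(O[Si](C(C)C)(C(C)C)C(C)C)c(OC)c1)O2 | intermediate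
11 | ethyl (2S,3S)-5-[(4-formyl-2-iodo-6-methoxyphenoxy)methyl]-7-methoxy-2-[3-methoxy-4-(triisopropylsilyloxy)phenyl]-2,3-dihydro-1-benzofuran-3-carboxylate | COc1cc(C=O)cc(I)c1OCc1cc(OC)c2c(c1)[C@H](C(=O)OCC)[C@@H](c1ccc(O[Si](C(C)C)(C(C)C)C(C)C)c(OC)c1)O2 | intermediate
12 | ethyl (2S,3S)-5-{[2-(1-diazo-2-ethoxy-2-oxoethyl)-4-formyl-6-methoxyphenoxy]methyl}-7-methoxy-2-[3-methoxy-4-(triisopropylsilyloxy)phenyl]-2,3-dihydro-1-benzofuran-3-carboxylate | CCOC(=O)C(=[N+]=[N-])c1cc(C=O)cc(OC)c1OCc1cc(OC)c2c(c1)[C@H](C(=O)OCC)[C@@H](c1ccc(O[Si](C(C)C)(C(C)C)C(C)C)c(OC)c1)O2 | intermediate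
13 | ethyl (2R,3S)-2-(DB2E)-5-formyl-7-methoxy-2,3-dihydro-1-benzofuran-3-carboxylate (new ring cis) | O=Cc1cc(OC)c2c(c1)[C@H](C(=O)OCC)[C@H](c1cc(OC)c3c(c1)[C@H](C(=O)OCC)[C@@H](c1ccc(O[Si](C(C)C)(C(C)C)C(C)C)c(OC)c1)O3)O2 | intermediate
14 | ethyl (2R,3R)-2-(DB2E)-5-formyl-7-methoxy-2,3-dihydro-1-benzofuran-3-carboxylate (new ring trans) | O=Cc1cc(OC)c2c(c1)[C@@H](C(=O)OCC)[C@H](c1cc(OC)c3c(c1)[C@H](C(=O)OCC)[C@@H](c1ccc(O[Si](C(C)C)(C(C)C)C(C)C)c(OC)c1)O3)O2 | intermediate
15 | ethyl (2R,3R)-2-(DB2E)-5-(3-ethoxy-3-oxopropanoyl)-7-methoxy-2,3-dihydro-1-benzofuran-3-carboxylate | CCOC(=O)CC(=O)c1cc(OC)c2c(c1)[C@@H](C(=O)OCC)[C@H](c1cc(OC)c3c(c1)[C@H](C(=O)OCC)[C@@H](c1ccc(O[Si](C(C)C)(C(C)C)C(C)C)c(OC)c1)O3)O2 | intermediate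
16 | homovanillic acid (4-hydroxy-3-methoxyphenylacetic acid) | COc1cc(CC(=O)O)ccc1O | starting material
17 | triisopropylsilyl 2-[3-methoxy-4-(triisopropylsilyloxy)phenyl]acetate | COc1cc(CC(=O)O[Si](C(C)C)(C(C)C)C(C)C)ccc1O[Si](C(C)C)(C(C)C)C(C)C | intermediate
18 | 2-[3-methoxy-4-(triisopropylsilyloxy)phenyl]acetic acid | COc1cc(CC(=O)O)ccc1O[Si](C(C)C)(C(C)C)C(C)C | intermediate
19 | 2-[3-methoxy-4-(triisopropylsilyloxy)phenyl]acetyl chloride | COc1cc(CC(=O)Cl)ccc1O[Si](C(C)C)(C(C)C)C(C)C | intermediate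
20 | 1-diazo-3-[3-methoxy-4-(triisopropylsilyloxy)phenyl]propan-2-one | COc1cc(CC(=O)C=[N+]=[N-])ccc1O[Si](C(C)C)(C(C)C)C(C)C | intermediate
21 | 1-chloro-3-[3-methoxy-4-(triisopropylsilyloxy)phenyl]propan-2-one | COc1cc(CC(=O)CCl)ccc1O[Si](C(C)C)(C(C)C)C(C)C | intermediate
22 | ethyl 2-[(2R,3R)-2-(DB2E)-3-(ethoxycarbonyl)-7-methoxy-2,3-dihydro-1-benzofuran-5-yl]-4-hydroxy-4-(ArT-methyl)-4,5-dihydrofuran-3-carboxylate (both C4 epimers) | CCOC(=O)C1=C(OCC1(O)Cc1ccc(O[Si](C(C)C)(C(C)C)C(C)C)c(OC)c1)c1cc(OC)c2c(c1)[C@@H](C(=O)OCC)[C@H](c1cc(OC)c3c(c1)[C@H](C(=O)OCC)[C@@H](c1ccc(O[Si](C(C)C)(C(C)C)C(C)C)c(OC)c1)O3)O2 | intermediate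
23 | ethyl 2-[(2R,3R)-2-(DB2E)-3-(ethoxycarbonyl)-7-methoxy-2,3-dihydro-1-benzofuran-5-yl]-4-(ArT-methyl)furan-3-carboxylate | CCOC(=O)c1c(Cc2ccc(O[Si](C(C)C)(C(C)C)C(C)C)c(OC)c2)coc1-c1cc(OC)c2c(c1)[C@@H](C(=O)OCC)[C@H](c1cc(OC)c3c(c1)[C@H](C(=O)OCC)[C@@H](c1ccc(O[Si](C(C)C)(C(C)C)C(C)C)c(OC)c1)O3)O2 | intermediate
24 | {2-[(2R,3S)-2-(DB2H)-3-(hydroxymethyl)-7-methoxy-2,3-dihydro-1-benzofuran-5-yl]-4-(ArT-methyl)furan-3-yl}methanol | OCc1c(Cc2ccc(O[Si](C(C)C)(C(C)C)C(C)C)c(OC)c2)coc1-c1cc(OC)c2c(c1)[C@@H](CO)[C@H](c1cc(OC)c3c(c1)[C@H](CO)[C@@H](c1ccc(O[Si](C(C)C)(C(C)C)C(C)C)c(OC)c1)O3)O2 | intermediate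
25 | [(2R,3R,4R)-2-[(2R,3S)-2-(DB2H)-3-(hydroxymethyl)-7-methoxy-2,3-dihydro-1-benzofuran-5-yl]-4-(ArT-methyl)oxolan-3-yl]methanol (all-cis oxolane, bis-TIPS ether of the target) | COc1cc(C[C@H]2CO[C@@H](c3cc(OC)c4c(c3)[C@@H](CO)[C@H](c3cc(OC)c5c(c3)[C@H](CO)[C@@H](c3ccc(O[Si](C(C)C)(C(C)C)C(C)C)c(OC)c3)O5)O4)[C@H]2CO)ccc1O[Si](C(C)C)(C(C)C)C(C)C | intermediate
26 | CNP0395728.1, {(2R,3S)-2-[(2S,3R)-2-(4-hydroxy-3-methoxyphenyl)-3-(hydroxymethyl)-7-methoxy-2,3-dihydro-1-benzofuran-5-yl]-5-[(2R,3R,4R)-4-(4-hydroxy-3-methoxybenzyl)-3-(hydroxymethyl)oxolan-2-yl]-7-methoxy-2,3-dihydro-1-benzofuran-3-yl}methanol | COc1cc(C[C@H]2CO[C@@H](c3cc(OC)c4c(c3)[C@@H](CO)[C@H](c3cc(OC)c5c(c3)[C@H](CO)[C@@H](c3ccc(O)c(OC)c3)O5)O4)[C@H]2CO)ccc1O | target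

**Totals**
Total step count: 15 (13 on the main line, 2 for chloroketone 21).
Longest linear sequence: 13 steps (vanillin 1 → 26: steps 1–9 and 12–15).

**Three steps most likely to fail**

Step 14, the asymmetric furan hydrogenation. The 2,3,4-trisubstitution and the free hydroxyls are outside the demonstrated scope, so it may stall at the enol ether stage or give poor facial selectivity. The fallback sets out from 24 and comes back at 25, and splits the dearomatisation into two individually precedented alkene hydrogenations. An Ir pyridine–phosphinite catalyst of the Pfaltz type (1–2 mol%, H2 50 bar, CH2Cl2, 40 °C) reduces only the trisubstituted C4=C5 bond, a 3-alkylfuran motif for which these catalysts give high ee. This gives the (4R)-4,5-dihydrofuran triol F1. Crabtree's catalyst (H2 1–5 bar, CH2Cl2) then delivers H2 to the tetrasubstituted enol ether under direction of the allylic CH2OH, on the face anti to the C4 benzyl group, and gives 25.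

Step 12, the Feist–Benary annulation. C-alkylation at CH2Cl would lead to the 2,3,5-isomer, and 21 can self-condense or quaternise pyridine. The fallback sets out from 21 (with 15) and comes back at 23, and replaces halide displacement by a Lewis-acid condensation of a hydroxy ketone. Heating 21 with sodium formate in aqueous ethanol (80 °C) gives 1-hydroxy-3-ArT-propan-2-one F2. F2 and 15 with ZnCl2 in toluene at 80 °C undergo Knoevenagel condensation at the ketone carbon, hemiketalisation by the primary OH and loss of two waters to give 23. The C–C bond can only form at the ketone carbon, so the 2,3,4-pattern is fixed.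

Step 9, the Roskamp homologation. With an electron-rich aryl aldehyde, aryl instead of hydride migration would give a 2-aryl-3-hydroxyacrylate, and the Lewis acid may attack the benzylic ethers. The fallback sets out from 14 and comes back at 15, and makes the C–C bond by addition and then adjusts the oxidation level. Reformatsky addition (Zn, ethyl bromoacetate, THF, rt; the zinc enolate ignores the two esters) gives ethyl (2R,3R)-2-(DB2E)-5-(3-ethoxy-1-hydroxy-3-oxopropyl)-7-methoxy-2,3-dihydro-1-benzofuran-3-carboxylate F3 as both carbinol epimers. Dess–Martin oxidation (CH2Cl2, NaHCO3) then gives 15.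

**Further compounds**
F1 | step 14 | [(4R)-2-[(2R,3S)-2-(DB2H)-3-(hydroxymethyl)-7-methoxy-2,3-dihydro-1-benzofuran-5-yl]-4-(ArT-methyl)-4,5-dihydrofuran-3-yl]methanol | COc1cc(C[C@H]2COC(c3cc(OC)c4c(c3)[C@@H](CO)[C@H](c3cc(OC)c5c(c3)[C@H](CO)[C@@H](c3ccc(O[Si](C(C)C)(C(C)C)C(C)C)c(OC)c3)O5)O4)=C2CO)ccc1O[Si](C(C)C)(C(C)C)C(C)C
F2 | step 12 | 1-hydroxy-3-[3-methoxy-4-(triisopropylsilyloxy)phenyl]propan-2-one | COc1cc(CC(=O)CO)ccc1O[Si](C(C)C)(C(C)C)C(C)C
F3 | step 9 | ethyl (2R,3R)-2-(DB2E)-5-(3-ethoxy-1-hydroxy-3-oxopropyl)-7-methoxy-2,3-dihydro-1-benzofuran-3-carboxylate (both carbinol epimers) | CCOC(=O)CC(O)c1cc(OC)c2c(c1)[C@@H](C(=O)OCC)[C@H](c1cc(OC)c3c(c1)[C@H](C(=O)OCC)[C@@H](c1ccc(O[Si](C(C)C)(C(C)C)C(C)C)c(OC)c1)O3)O2
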